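**Strategy.** The route rests on disconnecting the C3–C4 bond of ring A (C1–C5, C10) and exploits the C4 gem-dimethyl carbon flanked by the C3 carbonyl: C4 and one of its methyls are the isopropenyl group of (S)-carvone, and C3 is a nitrile carbon. In the last step an iron hydride adds a hydrogen atom to the isopropenyl CH2; the tertiary C4 radical closes ring A onto the nitrile, which creates the second methyl, the quaternary carbon and, after hydrolysis, the ketone in one operation. The precursor is a monocyclic cyclohexene (ring B) that already carries C5, C9 and C10 in their final configuration, the 2-cyanoethyl chain and the umbelliferone ether.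

Key step: step 7

Remark: drimane numbering is used for all intermediates (ring A = C1, C2, C3, C4, C5, C10; ring B = C5 to C10; C11 = the CH2O carbon); compounds 3 and 4 are carried on as mixtures of epimers at the methyl-bearing carbon (later C10), which is re-enolised in step 3.

**Step 1**
Reactants: 1 (S)-(+)-carvone
Product: 3 6-methylcarvone (5S,6R)-2,6-dimethyl-5-(prop-1-en-2-yl)cyclohex-2-en-1-one as the mixture with its C6 epimer, via carvone lithium dienolate 2 (not isolated)
Conditions: LiN(iPr)2, THF, −78 °C; MeI, −78 → 0 °C
Reagents that add atoms: methyl iodide, CI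
Why: Kinetic deprotonation at the α′-carbon gives the cross-conjugated lithium dienolate, which is C-methylated (enolate alkylation); the carvone stereocentre (C5) is untouched and the new centre need not be controlled (methyl mainly trans to isopropenyl) because it is re-enolised in step 3.

**Step 2**
Reactants: 3 6-methylcarvone
Product: 4 (1S,3R,4S,6S)-1,3-dimethyl-4-(prop-1-en-2-yl)-7-oxabicyclo[4.1.0]heptan-2-one (epoxy ketone; C3 epimers)
Conditions: 30% aq. H2O2, NaOH (cat.), MeOH, 0 °C
Reagents that add atoms: hydrogen peroxide, OO
Why: Weitz–Scheffer nucleophilic epoxidation touches only the enone (the isopropenyl group is inert to hydroperoxide anion); axial attack at C7 anti to the C5 isopropenyl group, as is the rule for carvone, should place the oxirane trans to isopropenyl and fix C7 and C8.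

**Step 3**
Reactants: 4 epoxy ketone; 5 acrylonitrile
Product: 6 3-[(1S,3R,4R,6S)-1,3-dimethyl-2-oxo-4-(prop-1-en-2-yl)-7-oxabicyclo[4.1.0]heptan-3-yl]propanenitrile
Conditions: KOtBu (10 mol%), tBuOH/THF, 0 °C → rt
Reagents that add atoms: none
Why: Base-catalysed cyanoethylation (Michael addition) is possible because the epoxy ketone has a single enolisable position (C10–H; C8 is fully substituted) and no enone is left for a second, ring-forming Michael addition; acrylonitrile should approach the tetrasubstituted enolate anti to the neighbouring isopropenyl group (pushed pseudoaxial by allylic strain with the C10 methyl), which sets the quaternary C10 with the chain trans to isopropenyl.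

**Step 4**
Reactants: 6 cyanoethyl epoxy ketone
Product: 7 3-[(1R,3R,4R,6S)-1,3-dimethyl-2-methylidene-4-(prop-1-en-2-yl)-7-oxabicyclo[4.1.0]heptan-3-yl]propanenitrile (vinyl epoxide)
Conditions: Ph3PCH3Br, KN(SiMe3)2, toluene, 0 °C; then 6, 0 → 80 °C
Reagents that add atoms: methyltriphenylphosphonium bromide, C[P+](c1ccccc1)(c1ccccc1)c1ccccc1.[Br-]
Why: Wittig methylenation with a hot, lithium-free ylide is tolerable because both α-carbons are fully substituted (no enolisation) and the oxirane carbon activates the hindered carbonyl, while the nitrile and the epoxide should survive; no stereocentre is affected.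

**Step 5**
Reactants: 7 vinyl epoxide; 8 umbelliferone (7-hydroxy-2H-chromen-2-one)
Product: 9 3-[(1R,4S,6R)-4-hydroxy-1,3-dimethyl-2-{[(2-oxo-2H-chromen-7-yl)oxy]methyl}-6-(prop-1-en-2-yl)cyclohex-2-en-1-yl]propanenitrile
Conditions: Pd(PPh3)4 (5 mol%), THF, 0 °C → rt
Reagents that add atoms: none
Why: Tsuji–Trost opening of the vinyl epoxide: zerovalent palladium ionises the allylic C8–O bond, the alkoxide deprotonates the acidic phenol, and the phenoxide attacks the unhindered CH2 terminus (C11) of the π-allyl instead of the fully substituted C8 (a tertiary ether would re-ionise), giving net 1,4-addition with a tetrasubstituted C8=C9 alkene; the C7–O bond is not broken, so C7 keeps its configuration.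

**Step 6**
Reactants: 9 allylic alcohol
Product: 12 3-[(1R,2S,6R)-1,3-dimethyl-2-{[(2-oxo-2H-chromen-7-yl)oxy]methyl}-6-(prop-1-en-2-yl)cyclohex-3-en-1-yl]propanenitrile, via sulfonylhydrazine adduct 10 (not isolated), via allylic diazene 11 (not isolated)
Conditions: 2-O2NC6H4SO2NHNH2 (NBSH), PPh3, DEAD, N-methylmorpholine, −30 °C; then 23 °C
Reagents that add atoms: none
Why: Reductive 1,3-transposition of an allylic alcohol through its monoalkyl diazene: Mitsunobu displacement at C7 goes with inversion, loss of sulfinic acid gives the diazene, and its concerted retro-ene loss of N2 delivers hydrogen to C9 on the face of the C7–N bond (opposite to the former hydroxyl, cis to the C10 methyl), so that 1,3-chirality transfer sets C9 with CH2OAr cis to the cyanoethyl chain, against the steric bias an external reagent would follow, and moves the alkene to C7=C8.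

**Step 7**
Reactants: 12 cyclisation precursor
Product: 14 7-{[(1S,4aS,8aR)-2,5,5,8a-tetramethyl-6-oxo-1,4,4a,5,6,7,8,8a-octahydronaphthalen-1-yl]methoxy}-2H-chromen-2-one (CNP0262399.6), via ketimine 13 (not isolated)
Conditions: Fe(acac)3 (30 mol%), PhSiH3, EtOH (0.01 M), 60 °C; then 1 M aq. HCl, THF, rt
Reagents that add atoms: water, O
Why: The iron hydride formed from Fe(acac)3 and PhSiH3 transfers a hydrogen atom to the CH2 terminus of the isopropenyl group, the tertiary C4 radical adds to the nitrile carbon C3, and the iminyl radical is reduced by divalent iron and protonated by ethanol to ketimine 13, which aqueous acid hydrolyses to the C3 ketone. The closest known reaction type is the iron-catalysed hydrogen-atom-transfer reductive cyclisation of alkenyl nitriles to cyclic ketones, a relative of Mukaiyama-type radical hydrofunctionalisation. Ring A (C1, C2, C3, C4, C5, C10) closes in the 6-exo-dig mode through a chair-like transition state with the C5 and C10 substituents both equatorial on ring B. No stereocentre is created (C4 carries two methyls); the trans ring fusion is inherited from the trans relation of isopropenyl group and cyanoethyl chain set in step 3, and C9 is not touched. The step needs hydrogen atom transfer to the 1,1-disubstituted alkene in preference to the trisubstituted C7=C8 alkene, and cyclisation in preference to reduction or addition to the coumarin; the higher rate of transfer to 1,1-disubstituted alkenes, the quaternary C10 that holds chain and radical close (Thorpe–Ingold effect) and high dilution should secure this.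

**Compound list**
1 | (S)-(+)-carvone, (5S)-2-methyl-5-(prop-1-en-2-yl)cyclohex-2-en-1-one | CC1=CC[C@H](C(C)=C)CC1=O | starting material
2 | carvone lithium dienolate, lithium (3S)-6-methyl-3-(prop-1-en-2-yl)cyclohexa-1,5-dien-1-olate | CC1=CC[C@H](C(C)=C)C=C1O[Li] | intermediate
3 | (5S,6R)-2,6-dimethyl-5-(prop-1-en-2-yl)cyclohex-2-en-1-one (major epimer; methyl trans to isopropenyl) | CC1=CC[C@H](C(C)=C)[C@@H](C)C1=O | intermediate
4 | (1S,3R,4S,6S)-1,3-dimethyl-4-(prop-1-en-2-yl)-7-oxabicyclo[4.1.0]heptan-2-one (oxirane trans to isopropenyl; major C3 epimer) | C[C@]12O[C@H]1C[C@H](C(C)=C)[C@@H](C)C2=O | intermediate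
5 | acrylonitrile | C=CC#N | starting material
6 | 3-[(1S,3R,4R,6S)-1,3-dimethyl-2-oxo-4-(prop-1-en-2-yl)-7-oxabicyclo[4.1.0]heptan-3-yl]propanenitrile (chain trans to isopropenyl, cis to oxirane) | C[C@]12O[C@H]1C[C@H](C(C)=C)[C@@](C)(CCC#N)C2=O | intermediate
7 | 3-[(1R,3R,4R,6S)-1,3-dimethyl-2-methylidene-4-(prop-1-en-2-yl)-7-oxabicyclo[4.1.0]heptan-3-yl]propanenitrile | C[C@]12O[C@H]1C[C@H](C(C)=C)[C@@](C)(CCC#N)C2=C | intermediate
8 | umbelliferone, 7-hydroxy-2H-chromen-2-one | Oc1ccc2ccc(=O)oc2c1 | starting material
9 | 3-[(1R,4S,6R)-4-hydroxy-1,3-dimethyl-2-{[(2-oxo-2H-chromen-7-yl)oxy]methyl}-6-(prop-1-en-2-yl)cyclohex-2-en-1-yl]propanenitrile (C7–OH cis to the cyanoethyl chain) | CC1=C(COc2ccc3ccc(=O)oc3c2)[C@](C)(CCC#N)[C@@H](C(C)=C)C[C@@H]1O | intermediate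
10 | N-(2-nitrobenzenesulfonyl)hydrazine adduct of 9 at C7 (C7–N with inverted configuration) | CC1=C(COc2ccc3ccc(=O)oc3c2)[C@](C)(CCC#N)[C@@H](C(C)=C)C[C@H]1N(N)S(=O)(=O)c1ccccc1[N+](=O)[O-] | intermediate
11 | allylic diazene at C7 (C7–N=NH, same configuration as 10) | CC1=C(COc2ccc3ccc(=O)oc3c2)[C@](C)(CCC#N)[C@@H](C(C)=C)C[C@H]1N=N | intermediate
12 | 3-[(1R,2S,6R)-1,3-dimethyl-2-{[(2-oxo-2H-chromen-7-yl)oxy]methyl}-6-(prop-1-en-2-yl)cyclohex-3-en-1-yl]propanenitrile (CH2OAr cis to the chain, trans to isopropenyl) | CC1=CC[C@H](C(C)=C)[C@@](C)(CCC#N)[C@H]1COc1ccc2ccc(=O)oc2c1 | intermediate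
13 | 7-{[(1S,4aS,8aR)-6-imino-2,5,5,8a-tetramethyl-1,4,4a,5,6,7,8,8a-octahydronaphthalen-1-yl]methoxy}-2H-chromen-2-one | CC1=CC[C@@H]2C(C)(C)C(=N)CC[C@@]2(C)[C@H]1COc1ccc2ccc(=O)oc2c1 | intermediate
14 | 7-{[(1S,4aS,8aR)-2,5,5,8a-tetramethyl-6-oxo-1,4,4a,5,6,7,8,8a-octahydronaphthalen-1-yl]methoxy}-2H-chromen-2-one | CC1=CC[C@@H]2C(C)(C)C(=O)CC[C@@]2(C)[C@H]1COc1ccc2ccc(=O)oc2c1 | target

**Step count.** Total: 7 steps. Longest linear sequence: 7 steps from (S)-carvone.

**Steps most likely to fail**

Step 7. Hydrogen atom transfer may not stay at the isopropenyl group: transfer to the trisubstituted C7=C8 alkene would reduce or shift it, and the tertiary radical may be reduced before the slow addition to the nitrile. The fallback moves the ring closure in front of the transposition and sets out from 9, whose second ring alkene is tetrasubstituted and inert to hydrogen atom transfer, so that more forcing conditions can be applied. Fe(acac)3, PhSiH3, EtOH, 60 °C should give the ketimine F1 and, after aqueous HCl, the bicyclic hydroxy ketone F2. Mitsunobu reaction with NBSH (PPh3, DEAD, −30 °C) at the allylic C7 hydroxyl (the hindered C3 ketone should condense only slowly with the hydrazide) should give the sulfonylhydrazine F3. On warming this should lose sulfinic acid to the allylic diazene F4, whose retro-ene loss of N2 delivers hydrogen to C9; the route is rejoined at 14.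

Step 4. Addition of the ylide to a carbonyl flanked by two fully substituted carbons may be too slow, so that at the temperature needed the ylide attacks the oxirane or acts as a base. The fallback is a two-stage Peterson olefination from 6: the small, hard organocerium reagent from Me3SiCH2Li and CeCl3 (THF, −78 °C, where ketone addition should outrun addition to the nitrile) should give the β-hydroxysilane F5, and KN(SiMe3)2 (THF, 0 °C) should induce syn-elimination to rejoin the route at 7.

Step 6. The Mitsunobu displacement at the hindered allylic C7 may run through ionisation to an allyl cation, which would erase the inversion on which the chirality transfer depends, or end in elimination to a diene. The fallback is a palladium-mediated formate hydrogenolysis from 9: formylation (HCO2H, Ac2O, pyridine) should give the allylic formate F6; with Pd(OAc)2 and PBu3 in THF, zerovalent palladium should ionise the formate with inversion and, after loss of CO2, deliver hydride from the metal to the more substituted terminus C9, anti to the former C7–O bond. This is the same face as in step 6 and rejoins the route at 12; the formate should ionise faster than the allylic aryl ether.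

**Further compounds**
F1 | step 7 | ketimine of F2 (C3=NH, ring A closed, C8=C9 alkene, C7–OH) | CC1=C(COc2ccc3ccc(=O)oc3c2)[C@]2(C)CCC(=N)C(C)(C)[C@H]2C[C@@H]1O
F2 | step 7 | bicyclic hydroxy ketone (trans-fused 3-oxo decalin with C8=C9 alkene, C7–OH cis to C1, C11 umbelliferyl ether) | CC1=C(COc2ccc3ccc(=O)oc3c2)[C@]2(C)CCC(=O)C(C)(C)[C@H]2C[C@@H]1O
F3 | step 7 | N-(2-nitrobenzenesulfonyl)hydrazine adduct of F2 at C7 (inverted) | CC1=C(COc2ccc3ccc(=O)oc3c2)[C@]2(C)CCC(=O)C(C)(C)[C@H]2C[C@H]1N(N)S(=O)(=O)c1ccccc1[N+](=O)[O-]
F4 | step 7 | allylic diazene derived from F3 (C7–N=NH) | CC1=C(COc2ccc3ccc(=O)oc3c2)[C@]2(C)CCC(=O)C(C)(C)[C@H]2C[C@H]1N=N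
F5 | step 4 | β-hydroxysilane from 6 (C9 carbinol bearing CH2SiMe3; C9 configuration immaterial) | C[C@]12O[C@H]1C[C@H](C(C)=C)[C@@](C)(CCC#N)C2(O)C[Si](C)(C)C
F6 | step 6 | allylic formate of 9 at C7 | CC1=C(COc2ccc3ccc(=O)oc3c2)[C@](C)(CCC#N)[C@@H](C(C)=C)C[C@@H]1OC=O
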